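(The data are calculated with constants of no real substance, noise included.)

Green and blue, the two flasks we must judge, hold electrophile and nucleophile with free base fed in, and on the recipe they differ from Monday's and Saturday's runs in the charge of free base.

in all of them: electrophile 0.20 M
- Monday's: nucleophile 0.50 M; free base 0.12 M (fed, over 5.0 h); run made earlier; the fed solution adds 0.20 times the starting volume
- Saturday's: nucleophile 0.50 M; free base 0.18 M (fed, over 5.0 h); run made earlier; the fed solution adds 0.20 times the starting volume
- green: nucleophile 0.500 M; free base 0.100 M (fed, over 5.0 h); the fed solution adds 0.20 times the starting volume; time 15 h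
- blue: nucleophile 0.500 M; free base 0.150 M (fed, over 5.0 h); the fed solution adds 0.20 times the starting volume; time 15 h

| run | time / h | electrophile / % | target / % |
|---|---|---|---|
| Monday's | 1.33 | 73.5 | 21.6 |
| Monday's | 2.00 | 65.1 | 26.0 |
| Monday's | 3.00 | 55.3 | 27.4 |
| Monday's | 4.00 | 47.5 | 27.0 |
| Monday's | 6.00 | 38.6 | 24.0 |
| Monday's | 10.0 | 26.1 | 16.9 |
| Monday's | 15.0 | 16.9 | 12.2 |
| Saturday's | 2.00 | 65.4 | 26.0 |
| Saturday's | 4.00 | 48.2 | 26.6 |
| Saturday's | 6.00 | 37.7 | 23.3 |
| Saturday's | 8.00 | 30.5 | 20.3 |
| Saturday's | 10.0 | 25.4 | 17.4 |
| Saturday's | 12.0 | 21.0 | 14.0 |
| Saturday's | 15.0 | 16.7 | 13.3 |

(readings scatter by 0.5 percentage points)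

- every charge counts on the volume at the start, and the solution that is fed holds the whole dose

1. part of the electrophile that has reacted at the end, green
2. part of the electrophile that has reacted at the end, blue
3. what raising the concentration of free base from its lowest to its highest value here does to the part of the electrophile that has reacted (changes below 5 percentage points count as none) (it falls / it rises / no change)

We take the numbers by what an error in them would cost, and we work with the fraction of electrophile left. The charges of electrophile and nucleophile, the dosing time, the feed volume and the end time stand in green and blue as in both runs, so we need no rate for them: the readings at that time already contain their effect. Next comes the free base. Saturday charged 1.50 times Monday's amount, yet the electrophile left at 15.0 h moved by 0.2 percentage points, less than the 0.71 points that scatter gives a difference of two readings. Taken at face value, that slope shifts green, 0.0200 M below Monday's charge, by 0.067 points, and parts green from blue by 0.17 points, under the 5 points that counts. What must be known well is the reading itself: the two runs average 16.8% left, good to 0.35 points, so we commit to 83.2% reacted in green and in blue, with no change. We carry the loss constant, an average over the run, which is the natural logarithm of one over the fraction of electrophile left, divided by the time, here 0.119 h⁻¹.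

The forecast gave 83% for green and 83.2% for blue, with no change as the trend, and held that “its loss looks zero-order in base”.

The flasks give 83.0% in green and 83.0% in blue, 0.0093 points apart, so the trend is no change.

    target ⇌ isomer of the product (K = 11.0, k = 0.00510 min⁻¹)
    electrophile + nucleophile ⇌ acid set free + target (K = 0.290, k = 0.00880 L mol⁻¹ min⁻¹)
    acid set free + free base ⇌ salt of the base, settled at all times (K = 16.0 L mol⁻¹)
    nucleophile + acid set free ⇌ protonated nucleophile, settled at all times (K = 4200 L mol⁻¹)
    2 electrophile → homo dimer (k = 1.40 × 10⁻⁵ L mol⁻¹ min⁻¹)

At the end green keeps 99.6% of its free base unbound, with 0.138 M of protonated nucleophile against 3.09 × 10⁻⁴ M of salt of the base. Green's 17% left gives a loss constant of 0.118 h⁻¹, against our 0.119 h⁻¹. Scaled by the nucleophile charge, our constant gives 65.2% of the electrophile left for a flask like green with 0.12 M of nucleophile, and that flask ends with 72.8% of its electrophile left.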